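Remarks and assumptions on the chemistry

- Locants are those of the briarane skeleton and are used for every intermediate: C1–C10 is the ten-membered ring (C15 is the methyl on C1), C11–C14 complete ring A (C20 is the methyl on C11), C16 is the methyl on C5, and C17–C19 are the lactone carbons (C18 is the methyl on C17). β is the face of the C1 methyl; α is the face of H10 in the target.
- Structure check: 5 is the endo, cis-fused adduct (H10 and the C1 methyl cis, the C11 acetoxy group trans to H10) and already has the C1 configuration of 34. Only C10 has to be inverted, and no structure needed correction.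
- Correction on control: a Lewis acid that binds the quinone through one point would sit on the more basic C2 carbonyl (the vinylogous ester) and could reverse the orientation of the diene. A two-point-binding titanium BINOLate, chelated by O9 and the methoxy oxygen, is therefore specified for the key step.
- The precursors 2 and 4 are kept unchanged. The acetate of 4 is orthogonal to the silyl ethers placed on O2 and O9 and is removed just before C11 is oxidised.
- The BINOL enantiomer in step 3 is the one that leads to the C1 configuration of 34.
- 4 is used as an (E)-enriched distillate; the (Z) isomer is a poor diene. 14 is drawn as the expected C11 epimer, and 26, 27 and 28 are C17 epimer mixtures; these centres are erased in steps 12 and 25.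

Structural features

The target is a briarane: a cyclohexene ring A (C1, C10–C14) is trans-fused through C1–C10 to a ten-membered carbocycle (C1–C10). The large ring holds the trisubstituted (Z)-C5=C6 alkene and is fused at C7–C8 to an α-methyl-α,β-dihydroxy-γ-lactone (O7–C19–C17–C8). Ten stereocentres are present: the contiguous run C7–C8–C9–C10–C1–C2–C3, the cis-diol pair C11–C12 in ring A, and C17. The quaternary C1 (methyl β) stands next to C10 (H α), and the fully substituted carbinols C8 and C17 stand side by side with their hydroxyls trans on the lactone. Three secondary acetates (C2, C3, C9) sit beside four free hydroxyls (tertiary at C8, C11 and C17, secondary allylic at C12), so the oxygens must be told apart late. The acetates are sensitive to base and can migrate to neighbouring hydroxyls, the allylic C12 carbinol is sensitive to acid, and the β-hydroxy lactone can undergo retro-aldol cleavage or dehydration. The real difficulty lies in closing the ten-membered ring, in the trans C1/C10 junction at a quaternary carbon, and in the C7/C8/C17 triad. The key step exploits the fact that C1 (methyl) and C10 lie in ring A between the oxygenated C2 and C9: this is the imprint of a 1-oxygenated butadiene (C11–C14) added across the methyl-bearing double bond of a 1,4-benzoquinone. The quinone carbons C3 and C8, told apart by a methoxy group on C8, mark the bond that is later cleaved to admit C4–C7.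

Logic of the disconnections

34 to 31 (through 33 and 32). No skeletal bond is cut; the three acetates are taken off and the 11,12-diol is tied into a ketal. The acetates cannot survive the organometallic steps, and O12 must be kept apart from O2, O3 and O9. The gain is a pattern with two protecting-group classes only (silyl ethers on the future acetate oxygens, one ketal on ring A). The forward demand is fluoride, then an acylation that spares tertiary hydroxyls, then mild acid.

31 to 30. C5=C6 is cut. It is the only alkene of the large ring, and both halves become simple alkenes (a vinyl group on C7, a methallyl unit on C3). The medium ring disappears, so every stereocentre can be set on open-chain or small-ring compounds. The forward step must close a ten-membered ring onto a trisubstituted alkene by metathesis at high dilution.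

30 to 25 (through 29, 28 and 26). C17–C18, the lactone bond O7–C19 and C8–C17 are cut. The two adjacent tertiary carbinols are then made one at a time, each by addition to a ketone with defined faces: C8 through chelation to O7, C17 on the lactone ring anti to the C9 branch. The lactone shrinks to a glycolate unit and a methyl Grignard reagent. The demand is an aldol addition to a hindered, enolisable ketone and ketone-over-lactone selectivity.

25 to 23 (through 24). C7–C8 is cut. C7, its oxygen and the vinyl handle arrive as one alkoxyallyl unit. The demand is reagent control of C7, because substrate bias next to the C9 silyloxy group cannot be trusted.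

23 to 20 (through 22 and 21). C3–C4 is cut. C3 is an aldehyde in 20, and the methallyl unit brings C4, C5, C16 and the second metathesis partner. The forward step must give 3R against the Felkin preference and must leave the ester alone.

20 to 17 (through 19 and 18). C3–C8 is reconnected and the oxygens on C11/C12 are removed. One oxidation in the forward sense serves both the enol ether (prelude to C3–C8 cleavage) and ring A. The gain is a bicyclic compound with ring B intact. The demand is site selectivity among three alkenes and α-face attack.

17 to 12 (through 16, 15, 14 and 13). C11–C20 is cut and the oxygen is moved from C13 back to C11. The cycloaddition leaves oxygen on C11 and the alkene at C12=C13, whereas 34 needs methyl and oxygen on C11, oxygen on C12 and the alkene at C13=C14. Methyl addition, 1,3-transposition and removal of the C13 oxygen bridge that gap. The demand is enone chemistry in the presence of an enol ether.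

12 to 6 (through 11, 10, 8 and 7). No skeletal bond is cut; the C2 and C9 carbinols go back to the quinone carbonyls. In the trans-fused ring hydride reaches both carbonyls from the α face, which is right for C2 and wrong for C9, so C9 is inverted. The demand is stepwise chemoselective reduction and a clean SN2 inversion.

6 to 5. C10 is epimerised. A cycloaddition can only deliver the cis junction. The demand is enolisation toward C10 without loss of the C11 acetate.

5 to 2 and 4. C1–C14 and C10–C11 are cut. Ring A, the quaternary C1 and the C2/C9 oxygens come from two small achiral partners. The demand is site, orientation, endo and enantiofacial control in one step.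

2 to 1 and 4 to 3. A phenol oxidation and an enol acetylation lead back to commercial materials.

Other disconnections considered

Alternative 1: The cut is C8–C17 together with the lactone ring. The β-hydroxy-γ-lactone A1 would form when SmI2 converts a 2-bromopropanoate ester on O7 into a trivalent samarium enolate that adds to a C8 ketone in a preformed ten-membered ring.
- In its favour: the congested C8 carbinol is made intramolecularly, so no external nucleophile has to reach a hindered ketone. The conditions are mild, and one step gives a C–C bond and a ring.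
- Against it here: the step presupposes the ten-membered ring, which is the hardest part and is left open. The C17 hydroxyl is still missing, and an oxidant approaching the lactone enolate anti to the C9 branch would be expected to give the cis-diol, not the trans-diol of the target. The α-acyloxy ketone is prone to acyl shift and to loss of its α-silyloxy group under SmI2.
- Comparison: on structure it addresses only the lactone, whereas the chosen key step delivers ring A, C1 and the C2/C9 oxygens. On mechanism it relies on a medium-ring conformation for C8, where the chosen plan uses an open-chain chelate and a rigid lactone for C8 and C17. On step economy for the lactone alone it is the better of the two (one step for C8–C17 and the ring against four). The two ideas are compatible and not exclusive.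

Alternative 2: The cut forms C1–C10 and breaks C3–C8. The potassium alkoxide of a trans-1,2-dialkenylcyclohexenol would undergo an anionic oxy-Cope shift to the ten-membered C8 ketone A2.
- In its favour: the ten-membered ring, the quaternary C1 and C10 arise in one sigmatropic step without any macrocyclisation. The (E)-C2=C3 alkene of A2 is ready for syn dihydroxylation to the C2/C3 diol, and the two vinyl groups close ring A by an easy six-membered metathesis.
- Against it here: the substrate needs two stereodefined trisubstituted alkenes and a trans-dialkenyl carbinol. C1 and C10 depend on chair against boat transition states and on both alkene geometries. C9 arrives as CH2 and must be oxidised next to the C8 ketone, in competition with C7.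
- Comparison: on structure this alternative is the better one for the ten-membered ring, which the chosen plan closes late by a demanding metathesis. The chosen plan is the better one for C1, whose absolute configuration comes from a catalytic cycloaddition of two commercial-type partners. On mechanism, both key steps are concerted pericyclic reactions with predictable relative stereochemistry. On step economy the two are probably equal, since the effort saved on ring closure is spent on the rearrangement substrate.

Alternative 3: The cut forms C4–C5 and breaks C2–C7. The potassium alkoxide of a C7-propynyl, C2-vinyl angular-methyl decalol would rearrange, through an allenolate, to the ring A-fused cyclodeca-2,5-dienone A3.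
- In its favour: C1, C10 and ring A are spectators taken from a classical trans-decalin, so the junction is never at risk. The ring expansion gives the ten-membered ring with the C5 methyl alkene and a C7 carbonyl in one step.
- Against it here: A3 has no oxygen on C2, C3 or C8, and C17–C19 are absent. The (Z)-C2=C3 alkene needs an anti dioxygenation, and C8 needs a later α-oxidation on a flexible dienone. The enone geometry rests on the protonation of the allenolate.
- Comparison: on structure it is equal to Alternative 2 and better than the chosen plan for ring formation, but worse in oxidation-state economy, because the chosen plan carries the C2, C3, C8 and C9 functions from the quinone. On mechanism it is a sigmatropic shift against a cycloaddition; the decalin it needs could itself come from the chosen quinone cycloaddition, so the two are complementary. On step economy the late oxygenations are likely to cost what the ring expansion saves.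

Key step: step 3

Step 1
Reactants: 1 2-methoxy-5-methylphenol
Product: 2 2-methoxy-5-methyl-1,4-benzoquinone
Conditions: Co(salen) [Co(C16H14N2O2)] (5 mol %), O2 (1 atm), DMF, 23 °C
Reagents that add atoms: dioxygen, O=O
Why: Cobalt–salen/O2 oxidation of a phenol with a free para position gives the para-quinone; the para carbon of 1 is C4, so methoxy and methyl end up 2,5 as required.

Step 2
Reactants: 3 (E)-but-2-enal
Product: 4 (E)-1-acetoxybuta-1,3-diene
Conditions: Ac2O, KOAc (cat.), reflux; fractional distillation
Reagents that add atoms: acetic anhydride, CC(=O)OC(C)=O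
Why: Enol acetylation of the enal through its extended enolate (O-acylation) gives the dienyl acetate; the (E) isomer is the major one and the only one that reacts readily as a diene.

Step 3
Reactants: 2 2-methoxy-5-methyl-1,4-benzoquinone; 4 (E)-1-acetoxybuta-1,3-diene
Product: 5 cis-fused ring A enedione adduct (11α-acetoxy, 10β-H, 1β-methyl; C2 and C9 ketones, C3=C8 methyl enol ether, C12=C13)
Conditions: BINOL (20 mol %, enantiomer chosen for the C1 configuration of 5), TiCl2(OiPr)2 (20 mol %, tetravalent titanium), 4 Å MS for catalyst formation, toluene/CH2Cl2, −30 → 0 °C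
Reagents that add atoms: none
Why: Concerted but asynchronous normal-demand [4+2] cycloaddition: the titanium BINOLate binds the quinone through the C9 carbonyl oxygen and the neighbouring methoxy oxygen, lowers the LUMO and makes C1 (β to C9=O) the most electrophilic carbon, so the bond from the unsubstituted diene terminus C14 to C1 runs ahead of C11–C10. The closest known reaction type is the Lewis acid-catalysed Diels–Alder reaction of 2-methoxy-5-methyl-1,4-benzoquinone with butadienes at its methyl-bearing double bond, together with the BINOL–titanium-catalysed enantioselective cycloaddition of quinones with 1-acyloxy dienes. Ring A is closed by suprafacial addition of the s-cis diene across C1=C10, the two new σ bonds (C1–C14, C10–C11) completing a six-membered ring in one step. C1 and C10 are set relative to each other by the suprafacial addition (methyl and H10 cis), C11 by the endo transition state (acetoxy trans to H10), and the absolute sense at C1 by the binaphthyl ligand, which shields one face of the chelated quinone. Site selectivity is secured by the methoxy group, which turns C3=C8 into a vinylogous ester double bond that does not compete. Orientation is secured by the two-point binding at O9 and the methoxy oxygen; an acid that binds through one point would prefer the more basic C2 carbonyl and could turn the diene around. The catalyst also lets the reaction run below 0 °C, where the adduct should not yet lose acetic acid. The quaternary C1 made here is not touched again.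

Step 4
Reactants: 5 cis-fused ring A enedione adduct
Product: 6 trans-fused enedione (10α-H epimer of 5)
Conditions: p-TsOH·H2O (5 mol %), CH2Cl2, 23 °C
Reagents that add atoms: none
Why: Acid-catalysed enolisation toward C10, the only enolisable position, should equilibrate the junction to the trans-fused enedione, the thermodynamic epimerisation known for angular-methyl quinone adducts; acid is chosen because the C10 enolate formed by base would expel the C11 acetate. C10 is set here (H α, trans to the C1 methyl).

Step 5
Reactants: 6 trans-fused enedione
Product: 7 9β-hydroxy enone (C9 carbinol, C2 vinylogous ester intact)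
Conditions: NaBH4, CeCl3·7H2O, MeOH/CH2Cl2, −78 °C
Reagents that add atoms: none
Why: Luche 1,2-reduction takes the C9 carbonyl and leaves the C2 carbonyl, a vinylogous ester; hydride should come from the α face because the axial C1 methyl blocks the β trajectory, giving the 9β (axial) alcohol, which is the wrong epimer and is inverted in step 6.

Step 6
Reactants: 7 9β-hydroxy enone
Product: 8 9α-formate
Conditions: PPh3, DIAD, HCO2H, THF, 0 → 23 °C
Reagents that add atoms: formic acid, O=CO
Why: Mitsunobu reaction displaces the activated axial allylic C9 oxygen with inversion (SN2) and gives the equatorial 9α ester; formic acid is small and acidic enough to outrun elimination toward C10, and its ester can be cleaved beside an acetate.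

Step 7
Reactants: 8 9α-formate
Product: 10 2β,9α-diol 11α-acetate, via 2β-hydroxy 9α-formate 9 (not isolated)
Conditions: NaBH4, CeCl3·7H2O, MeOH, −20 → 0 °C; then KHCO3, MeOH/H2O, 0 °C
Reagents that add atoms: none
Why: A second Luche reduction at higher temperature reduces the C2 vinylogous ester carbonyl 1,2 from the α face (anti to the adjacent axial C1 methyl) and sets the 2β carbinol; bicarbonate methanolysis then removes the formate, which is far more labile than the acetate. The acid-sensitive allylic enol ether diol is kept cold and basic.

Step 8
Reactants: 10 2β,9α-diol 11α-acetate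
Product: 11 2β,9α-bis(tert-butyldimethylsilyl) ether 11α-acetate
Conditions: TBSOTf, 2,6-lutidine, CH2Cl2, −78 → 0 °C
Reagents that add atoms: tert-butyldimethylsilyl triflate, CC(C)(C)[Si](C)(C)OS(=O)(=O)C(F)(F)F
Why: The silyl triflate with a hindered pyridine base silylates both secondary hydroxyls, including the neopentyl C2 one, without touching the acetate or the enol ether; the amine base is too weak to move the acetyl group.

Step 9
Reactants: 11 bis-silyl ether 11α-acetate
Product: 12 11α-alcohol
Conditions: K2CO3, MeOH, 0 → 23 °C
Reagents that add atoms: none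
Why: Mild transesterification removes the only ester and leaves silyl ethers and enol ether; no ketone is present, so no elimination can follow.

Step 10
Reactants: 12 11α-alcohol
Product: 13 C11 enone (C12=C13 conjugated)
Conditions: Dess–Martin periodinane, NaHCO3, CH2Cl2, 0 → 23 °C
Reagents that add atoms: none
Why: Buffered Dess–Martin oxidation of the allylic alcohol gives the enone under neutral conditions, so C10 should not epimerise and the β-silyloxy group should not be lost.

Step 11
Reactants: 13 C11 enone
Product: 14 11-methyl tertiary allylic alcohol (11β-OH, 11α-methyl expected)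
Conditions: MeLi, CeCl3, THF, −78 °C
Reagents that add atoms: methyllithium, [Li]C
Why: The organocerium reagent adds 1,2 to the enolisable enone without deprotonating C10; attack anti to the axial C1 methyl should give mainly the 11β-alcohol, and this centre is erased in step 12.

Step 12
Reactants: 14 tertiary allylic alcohol
Product: 15 C13 enone with C11(methyl)=C12
Conditions: (C5H5NH)[CrO3Cl] (pyridinium chlorochromate), NaOAc, 4 Å MS, CH2Cl2, 23 °C
Reagents that add atoms: none
Why: Babler–Dauben oxidative 1,3-transposition: the chromate ester of the tertiary allylic alcohol shifts [3,3] to C13 and is oxidised to the β-methyl enone, which moves the oxygen to C13 and places the C20 methyl on an sp2 C11. The acetate buffer protects the hindered enol ether, whose oxygen-bearing carbon carries no hydrogen.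

Step 13
Reactants: 15 C13 enone
Product: 16 dienyl triflate (C11=C12, C13(OTf)=C14)
Conditions: LiN(iPr)2, THF, −78 °C; PhNTf2, −78 → 0 °C
Reagents that add atoms: N-phenylbis(trifluoromethanesulfonimide), O=S(=O)(N(c1ccccc1)S(=O)(=O)C(F)(F)F)C(F)(F)F
Why: Kinetic deprotonation of the enone at its only α′ position (C14) and O-triflation of the cross-conjugated dienolate give the dienyl triflate regiospecifically.

Step 14
Reactants: 16 dienyl triflate
Product: 17 ring A diene (C11(methyl)=C12–C13=C14)
Conditions: Pd(OAc)2 (5 mol %), PPh3, Bu3N, HCO2H, DMF, 50 °C
Reagents that add atoms: none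
Why: Palladium-catalysed formate reduction of an enol triflate (oxidative addition to zerovalent palladium, formate exchange, decarboxylation, reductive elimination) replaces OTf by H without moving the double bond.

Step 15
Reactants: 17 ring A diene
Product: 18 11α,12α-diol with ring B acyloin (3α-hydroxy, C8 ketone)
Conditions: OsO4 (5 mol %), N-methylmorpholine N-oxide (2.3 equiv), acetone/H2O, 0 → 23 °C
Reagents that add atoms: N-methylmorpholine N-oxide, C[N+]1([O-])CCOCC1; water, O
Why: Osmium tetroxide should add to the two most electron-rich double bonds, the trisubstituted C11=C12 bond of the diene and the enol ether; the diene is attacked on the α face, anti to the axial C1 methyl, which sets C11 (OH α, methyl β) and C12 (OH α) in one syn addition, while C13=C14 is hindered and then deactivated as an allylic diol. The enol ether diol loses methanol to the 3-hydroxy-8-ketone, whose C3 centre is destroyed in step 17.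

Step 16
Reactants: 18 diol acyloin
Product: 19 11,12-acetonide acyloin
Conditions: 2,2-dimethoxypropane, PPTS (cat.), acetone, 23 °C
Reagents that add atoms: 2,2-dimethoxypropane, COC(C)(C)OC
Why: Acid-catalysed transketalisation forms the five-membered acetonide only on the cis-11,12-diol; it masks the secondary C12 hydroxyl, which must carry no acetate at the end.

Step 17
Reactants: 19 acetonide acyloin
Product: 20 seco aldehyde ester (C3 aldehyde, C8 methyl ester)
Conditions: Pb(OAc)4, MeOH/benzene, 0 °C
Reagents that add atoms: methanol, CO
Why: Criegee cleavage of the α-hydroxy ketone by lead tetraacetate in methanol breaks C3–C8 and gives the C3 aldehyde and the C8 methyl ester directly; it is the equivalent of ozonising the enol ether and spares the ring A alkene.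

Step 18
Reactants: 20 seco aldehyde ester
Product: 21 C3 homoallylic alcohol (3R, hydroxyl α)
Conditions: methallylMgCl, (+)-Ipc2BOMe, Et2O, −78 °C; then 20, −78 °C; NaBO3·4H2O, THF/H2O
Reagents that add atoms: methallylmagnesium chloride, CC(=C)C[Mg]Cl
Why: Brown methallylboration through a closed chair transition state is reagent-controlled; the borane from (−)-α-pinene should give the 3R carbinol against the Felkin preference of the α-silyloxy aldehyde, and it does not touch the ester.

Step 19
Reactants: 21 C3 homoallylic alcohol
Product: 22 3-O-tert-butyldimethylsilyl ether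
Conditions: TBSOTf, 2,6-lutidine, CH2Cl2, −78 → 0 °C
Reagents that add atoms: tert-butyldimethylsilyl triflate, CC(C)(C)[Si](C)(C)OS(=O)(=O)C(F)(F)F
Why: Silylation of the hindered secondary hydroxyl with the triflate puts O3 in the same protecting-group class as O2 and O9, so that the three are freed together.

Step 20
Reactants: 22 silyl ether methyl ester
Product: 23 C8 aldehyde
Conditions: iBu2AlH, CH2Cl2, −78 °C; Rochelle salt
Reagents that add atoms: none
Why: Half-reduction of an α-silyloxy ester stops at the aldehyde because the tetrahedral aluminium hemiacetal is stable at −78 °C.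

Step 21
Reactants: 23 C8 aldehyde
Product: 24 7-O-methoxymethyl 8-hydroxy vinyl adduct (7S, 8R)
Conditions: allyl methoxymethyl ether, sec-BuLi, THF, −78 °C; (+)-Ipc2BOMe; BF3·OEt2; then 23, −78 °C; NaBO3·4H2O
Reagents that add atoms: allyl methoxymethyl ether, C=CCOCOC
Why: Brown (Z)-γ-alkoxyallylboration forms C7–C8 through a closed chair transition state and gives the syn 7-alkoxy-8-hydroxy pair with a vinyl group on C7; the pinene antipode is chosen for 7S, and the C8 carbinol is oxidised next.

Step 22
Reactants: 24 vinyl adduct
Product: 25 C8 ketone
Conditions: Dess–Martin periodinane, NaHCO3, CH2Cl2, 0 → 23 °C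
Reagents that add atoms: none
Why: Neutral Dess–Martin oxidation gives the α,α′-dioxygenated ketone without moving the β,γ double bond into conjugation.

Step 23
Reactants: 25 C8 ketone
Product: 26 glycolate aldol adduct (C8 tertiary carbinol, C17 epimer mixture)
Conditions: methyl 2-(methoxymethoxy)acetate, LiN(iPr)2, THF, −78 °C; CeCl3; then 25, −78 °C
Reagents that add atoms: methyl 2-(methoxymethoxy)acetate, COCOCC(=O)OC
Why: Aldol addition of the cerium ester enolate under chelation control (the metal bridges the C8 carbonyl and the C7 ether oxygen, attack passes the C7 hydrogen) should set the C8 carbinol as in the target; cerium lowers the basicity so that the acidic C7–H is not removed.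

Step 24
Reactants: 26 glycolate aldol adduct
Product: 28 α-hydroxy-γ-lactone (C17 epimer mixture), via triol methyl ester 27 (not isolated)
Conditions: TMSOTf, 2,2′-bipyridyl, CH2Cl2, 0 °C; then H2O; PPTS (cat.), CH2Cl2, 23 °C
Reagents that add atoms: none
Why: The silyl triflate–bipyridyl pair converts methoxymethyl ethers into pyridinium salts that water hydrolyses, while the ketal and the silyl ethers remain; the freed C7 hydroxyl then closes the γ-lactone on the methyl ester, and O9 is still silylated and cannot compete.

Step 25
Reactants: 28 α-hydroxy-γ-lactone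
Product: 29 α-keto-γ-lactone
Conditions: Dess–Martin periodinane, NaHCO3, CH2Cl2, 23 °C
Reagents that add atoms: none
Why: Oxidation of the secondary α-hydroxyl gives a non-enolisable α-keto lactone; the tertiary C8 hydroxyl is inert.

Step 26
Reactants: 29 α-keto-γ-lactone
Product: 30 lactone diene (17-methyl carbinol, metathesis substrate)
Conditions: MeMgBr (3 equiv), THF, −78 °C
Reagents that add atoms: methylmagnesium bromide, C[Mg]Br
Why: Grignard addition to the highly electrophilic ketone of the α-keto lactone is faster than attack on the lactone carbonyl; the methyl group should enter from the face of the C8 oxygen, anti to the bulky C9 branch and guided by the magnesium alkoxide, which sets C17 (methyl cis to the 8-hydroxyl, hydroxyls trans).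

Step 27
Reactants: 30 lactone diene
Product: 31 ten-membered ring lactone (2,3,9-tris-silyl ether, 11,12-acetonide)
Conditions: second-generation Hoveyda–Grubbs catalyst RuCl2(H2IMes)(=CH–C6H4-2-OiPr) (15 mol %), 1,4-benzoquinone (cat.), toluene, 1 mM, 90 °C
Reagents that add atoms: none
Why: Ring-closing metathesis between the vinyl group on C7 and the 1,1-disubstituted C5 alkene forms C5=C6 and the ten-membered ring with loss of ethylene; the ring-cis (Z) geometry is the one a ten-membered ring accommodates, high dilution suppresses oligomers, and the ring A cyclohexene does not open.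

Step 28
Reactants: 31 ten-membered ring lactone
Product: 32 2,3,9-triol 11,12-acetonide
Conditions: HF·pyridine, pyridine, THF, 0 → 40 °C
Reagents that add atoms: none
Why: Buffered fluoride cleaves the three secondary silyl ethers and spares the ketal, the lactone and the tertiary alcohols.

Step 29
Reactants: 32 triol acetonide
Product: 33 2,3,9-triacetate 11,12-acetonide
Conditions: Ac2O, pyridine, DMAP (cat.), CH2Cl2, 0 → 23 °C
Reagents that add atoms: acetic anhydride, CC(=O)OC(C)=O
Why: Acylation under nucleophilic catalysis esterifies the three secondary hydroxyls; the tertiary C8 and C17 hydroxyls react far more slowly and O12 is masked.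

Step 30
Reactants: 33 triacetate acetonide
Product: 34 CNP0269341.1
Conditions: AcOH/H2O (4:1), 40 °C
Reagents that add atoms: none
Why: Mild aqueous acid hydrolyses the ketal and leaves the acetates and the lactone, freeing the 11,12-diol of the target.

Compound list

1 | 2-methoxy-5-methylphenol | COc1ccc(C)cc1O | starting material
2 | 2-methoxy-5-methyl-1,4-benzoquinone | COC1=CC(=O)C(C)=CC1=O | intermediate
3 | (E)-but-2-enal | C/C=C/C=O | starting material
4 | (E)-1-acetoxybuta-1,3-diene | CC(=O)O/C=C/C=C | intermediate
5 | cis-fused ring A enedione adduct (11α-OAc, 10β-H, 1β-methyl) | O=C1[C@@H]2[C@H](OC(C)=O)C=CC[C@]2(C)C(=O)C=C1OC | intermediate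
6 | trans-fused enedione (10α-H) | O=C1[C@H]2[C@H](OC(C)=O)C=CC[C@]2(C)C(=O)C=C1OC | intermediate
7 | 9β-hydroxy enone | O[C@H]1[C@H]2[C@H](OC(C)=O)C=CC[C@]2(C)C(=O)C=C1OC | intermediate
8 | 9α-formate | O=CO[C@@H]1[C@H]2[C@H](OC(C)=O)C=CC[C@]2(C)C(=O)C=C1OC | intermediate
9 | 2β-hydroxy 9α-formate (not isolated) | O=CO[C@@H]1[C@H]2[C@H](OC(C)=O)C=CC[C@]2(C)[C@@H](O)C=C1OC | intermediate
10 | 2β,9α-diol 11α-acetate | O[C@@H]1[C@H]2[C@H](OC(C)=O)C=CC[C@]2(C)[C@@H](O)C=C1OC | intermediate
11 | 2β,9α-bis(TBS) ether 11α-acetate | CC(C)(C)[Si](C)(C)O[C@@H]1[C@H]2[C@H](OC(C)=O)C=CC[C@]2(C)[C@@H](O[Si](C)(C)C(C)(C)C)C=C1OC | intermediate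
12 | 11α-alcohol | CC(C)(C)[Si](C)(C)O[C@@H]1[C@H]2[C@H](O)C=CC[C@]2(C)[C@@H](O[Si](C)(C)C(C)(C)C)C=C1OC | intermediate
13 | C11 enone | CC(C)(C)[Si](C)(C)O[C@@H]1[C@H]2C(=O)C=CC[C@]2(C)[C@@H](O[Si](C)(C)C(C)(C)C)C=C1OC | intermediate
14 | 11-methyl tertiary allylic alcohol (11β-OH expected) | CC(C)(C)[Si](C)(C)O[C@@H]1[C@H]2[C@@](C)(O)C=CC[C@]2(C)[C@@H](O[Si](C)(C)C(C)(C)C)C=C1OC | intermediate
15 | C13 enone with C11(methyl)=C12 | CC(C)(C)[Si](C)(C)O[C@@H]1[C@H]2C(C)=CC(=O)C[C@]2(C)[C@@H](O[Si](C)(C)C(C)(C)C)C=C1OC | intermediate
16 | dienyl triflate | CC(C)(C)[Si](C)(C)O[C@@H]1[C@H]2C(C)=CC(OS(=O)(=O)C(F)(F)F)=C[C@]2(C)[C@@H](O[Si](C)(C)C(C)(C)C)C=C1OC | intermediate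
17 | ring A diene | CC(C)(C)[Si](C)(C)O[C@@H]1[C@H]2C(C)=CC=C[C@]2(C)[C@@H](O[Si](C)(C)C(C)(C)C)C=C1OC | intermediate
18 | 11α,12α-diol with ring B acyloin | CC(C)(C)[Si](C)(C)O[C@@H]1[C@H]2[C@](C)(O)[C@H](O)C=C[C@]2(C)[C@@H](O[Si](C)(C)C(C)(C)C)[C@H](O)C1=O | intermediate
19 | 11,12-acetonide acyloin | CC(C)(C)[Si](C)(C)O[C@@H]1[C@H]2[C@]3(C)OC(C)(C)O[C@@H]3C=C[C@]2(C)[C@@H](O[Si](C)(C)C(C)(C)C)[C@H](O)C1=O | intermediate
20 | seco aldehyde ester | COC(=O)[C@H](O[Si](C)(C)C(C)(C)C)[C@H]1[C@]2(C)OC(C)(C)O[C@@H]2C=C[C@]1(C)[C@@H](O[Si](C)(C)C(C)(C)C)C=O | intermediate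
21 | C3 homoallylic alcohol | COC(=O)[C@H](O[Si](C)(C)C(C)(C)C)[C@H]1[C@]2(C)OC(C)(C)O[C@@H]2C=C[C@]1(C)[C@@H](O[Si](C)(C)C(C)(C)C)[C@H](O)CC(C)=C | intermediate
22 | 3-O-TBS ether methyl ester | COC(=O)[C@H](O[Si](C)(C)C(C)(C)C)[C@H]1[C@]2(C)OC(C)(C)O[C@@H]2C=C[C@]1(C)[C@@H](O[Si](C)(C)C(C)(C)C)[C@H](O[Si](C)(C)C(C)(C)C)CC(C)=C | intermediate
23 | C8 aldehyde | O=C[C@H](O[Si](C)(C)C(C)(C)C)[C@H]1[C@]2(C)OC(C)(C)O[C@@H]2C=C[C@]1(C)[C@@H](O[Si](C)(C)C(C)(C)C)[C@H](O[Si](C)(C)C(C)(C)C)CC(C)=C | intermediate
24 | 7-O-MOM 8-hydroxy vinyl adduct | C=C[C@H](OCOC)[C@@H](O)[C@H](O[Si](C)(C)C(C)(C)C)[C@H]1[C@]2(C)OC(C)(C)O[C@@H]2C=C[C@]1(C)[C@@H](O[Si](C)(C)C(C)(C)C)[C@H](O[Si](C)(C)C(C)(C)C)CC(C)=C | intermediate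
25 | C8 ketone | C=C[C@H](OCOC)C(=O)[C@H](O[Si](C)(C)C(C)(C)C)[C@H]1[C@]2(C)OC(C)(C)O[C@@H]2C=C[C@]1(C)[C@@H](O[Si](C)(C)C(C)(C)C)[C@H](O[Si](C)(C)C(C)(C)C)CC(C)=C | intermediate
26 | glycolate aldol adduct | C=C[C@H](OCOC)[C@@](O)(C(OCOC)C(=O)OC)[C@H](O[Si](C)(C)C(C)(C)C)[C@H]1[C@]2(C)OC(C)(C)O[C@@H]2C=C[C@]1(C)[C@@H](O[Si](C)(C)C(C)(C)C)[C@H](O[Si](C)(C)C(C)(C)C)CC(C)=C | intermediate
27 | triol methyl ester (not isolated) | C=C[C@H](O)[C@@](O)(C(O)C(=O)OC)[C@H](O[Si](C)(C)C(C)(C)C)[C@H]1[C@]2(C)OC(C)(C)O[C@@H]2C=C[C@]1(C)[C@@H](O[Si](C)(C)C(C)(C)C)[C@H](O[Si](C)(C)C(C)(C)C)CC(C)=C | intermediate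
28 | α-hydroxy-γ-lactone | C=C[C@@H]1OC(=O)C(O)[C@@]1(O)[C@H](O[Si](C)(C)C(C)(C)C)[C@H]2[C@]3(C)OC(C)(C)O[C@@H]3C=C[C@]2(C)[C@@H](O[Si](C)(C)C(C)(C)C)[C@H](O[Si](C)(C)C(C)(C)C)CC(C)=C | intermediate
29 | α-keto-γ-lactone | C=C[C@@H]1OC(=O)C(=O)[C@@]1(O)[C@H](O[Si](C)(C)C(C)(C)C)[C@H]2[C@]3(C)OC(C)(C)O[C@@H]3C=C[C@]2(C)[C@@H](O[Si](C)(C)C(C)(C)C)[C@H](O[Si](C)(C)C(C)(C)C)CC(C)=C | intermediate
30 | lactone diene | C=C[C@@H]1OC(=O)[C@@](C)(O)[C@@]1(O)[C@H](O[Si](C)(C)C(C)(C)C)[C@H]2[C@]3(C)OC(C)(C)O[C@@H]3C=C[C@]2(C)[C@@H](O[Si](C)(C)C(C)(C)C)[C@H](O[Si](C)(C)C(C)(C)C)CC(C)=C | intermediate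
31 | ten-membered ring lactone, tris-TBS ether acetonide | CC(C)(C)[Si](C)(C)O[C@@H]1[C@H]2[C@]3(C)OC(C)(C)O[C@@H]3C=C[C@]2(C)[C@@H](O[Si](C)(C)C(C)(C)C)[C@H](O[Si](C)(C)C(C)(C)C)C/C(C)=C\[C@@H]2OC(=O)[C@@](C)(O)[C@]21O | intermediate
32 | 2,3,9-triol 11,12-acetonide | O[C@@H]1[C@H]2[C@]3(C)OC(C)(C)O[C@@H]3C=C[C@]2(C)[C@@H](O)[C@H](O)C/C(C)=C\[C@@H]2OC(=O)[C@@](C)(O)[C@]21O | intermediate
33 | 2,3,9-triacetate 11,12-acetonide | CC(=O)O[C@@H]1[C@H]2[C@]3(C)OC(C)(C)O[C@@H]3C=C[C@]2(C)[C@@H](OC(C)=O)[C@H](OC(C)=O)C/C(C)=C\[C@@H]2OC(=O)[C@@](C)(O)[C@]21O | intermediate
34 | CNP0269341.1 | CC(=O)O[C@@H]1[C@H]2[C@](C)(O)[C@H](O)C=C[C@]2(C)[C@@H](OC(C)=O)[C@H](OC(C)=O)C/C(C)=C\[C@@H]2OC(=O)[C@@](C)(O)[C@]21O | target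

Total step count: 30. Longest linear sequence: 29 steps (1 → 34 through steps 1 and 3–30; the same length from 3 through steps 2–30).

Least certain steps

Step 3 (key step). The most likely failure is binding of the Lewis acid at the C2 carbonyl in place of the O9/methoxy chelate, which would turn the diene around, or a weak facial bias that gives low enantiomeric purity; the acetoxy diene may also be ionised by the acid. Fallback: setting out from 2 and 4, the cycloaddition is run thermally without catalyst (toluene, 60–80 °C), where the orientation rests on the unperturbed quinone. This should give 5 together with its mirror image, the ent-adduct F1. An esterase or lipase screened for the antipode (pH 7 buffer) would hydrolyse the acetate of F1 to the ent-11-hydroxy adduct F2, which is separated, and the route is rejoined at 5.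

Step 4. The risk is loss of acetic acid across C10–C11 once C10 is enolised, or an equilibrium that does not lie far on the trans side because the equatorial C11 acetoxy group clashes with the C9 carbonyl. Fallback: setting out from 5, the enol is trapped under conditions that do not allow elimination (TMSOTf, Et3N, CH2Cl2, −78 °C) as the C9 silyl dienol ether F3. Kinetic C-protonation at −78 °C (camphorsulfonic acid, CH2Cl2/MeOH), with the proton delivered anti to the C1 methyl, should give the trans junction, and the route is rejoined at 6.

Step 15. The risk is poor site selectivity within the diene (attack at C13=C14, or a second dihydroxylation of ring A) and incomplete α-face preference. Fallback: setting out from 16, where C13=C14 is switched off by the triflate, OsO4/N-methylmorpholine N-oxide should give the vinyl triflate diol acyloin F4. 2,2-Dimethoxypropane/PPTS then gives its acetonide F5, and the palladium-catalysed formate reduction of step 14 (Pd(OAc)2, PPh3, Bu3N, HCO2H) removes the triflate; the route is rejoined at 19.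

Step 23. The risk is proton transfer from the doubly activated C7–H of the hindered ketone instead of addition, reversal of the aldol, and incomplete chelation control. Fallback: setting out from 25, the less basic Reformatsky reagent from methyl bromoacetate and zinc (THF, 0 °C) should give the β-hydroxy ester F6. The conditions of step 24 then give the β-hydroxy-γ-lactone F7, and hydroxylation of its dianion (LiN(SiMe3)2, then 2-(phenylsulfonyl)-3-phenyloxaziridine, −78 °C) introduces the C17 oxygen; the route is rejoined at 28.

Step 27. The risk is oligomerisation by cross-metathesis, failure of the two hindered alkenes to engage once the trans-fused lactone restricts the chain, and alkene migration by ruthenium hydrides. Fallback: the ring is closed before the lactone exists. Setting out from 26, the same catalyst at high dilution should give the macrocyclic aldol adduct F8. The conditions of step 24 give the macrocyclic α-hydroxy lactone F9, Dess–Martin oxidation gives the macrocyclic α-keto lactone F10, and MeMgBr addition as in step 26 rejoins the route at 31.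

Further compounds

F1 | step 3 | ent-adduct (enantiomer of 5) | O=C1[C@H]2[C@@H](OC(C)=O)C=CC[C@@]2(C)C(=O)C=C1OC
F2 | step 3 | ent-11-hydroxy adduct | O=C1[C@H]2[C@@H](O)C=CC[C@@]2(C)C(=O)C=C1OC
F3 | step 4 | C9 silyl dienol ether | C[Si](C)(C)OC1=C2[C@H](OC(C)=O)C=CC[C@]2(C)C(=O)C=C1OC
F4 | step 15 | vinyl triflate diol acyloin | CC(C)(C)[Si](C)(C)O[C@@H]1[C@H]2[C@](C)(O)[C@H](O)C(OS(=O)(=O)C(F)(F)F)=C[C@]2(C)[C@@H](O[Si](C)(C)C(C)(C)C)[C@H](O)C1=O
F5 | step 15 | vinyl triflate acetonide acyloin | CC(C)(C)[Si](C)(C)O[C@@H]1[C@H]2[C@]3(C)OC(C)(C)O[C@@H]3C(OS(=O)(=O)C(F)(F)F)=C[C@]2(C)[C@@H](O[Si](C)(C)C(C)(C)C)[C@H](O)C1=O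
F6 | step 23 | β-hydroxy ester (Reformatsky adduct) | C=C[C@H](OCOC)[C@@](O)(CC(=O)OC)[C@H](O[Si](C)(C)C(C)(C)C)[C@H]1[C@]2(C)OC(C)(C)O[C@@H]2C=C[C@]1(C)[C@@H](O[Si](C)(C)C(C)(C)C)[C@H](O[Si](C)(C)C(C)(C)C)CC(C)=C
F7 | step 23 | β-hydroxy-γ-lactone | C=C[C@@H]1OC(=O)C[C@@]1(O)[C@H](O[Si](C)(C)C(C)(C)C)[C@H]2[C@]3(C)OC(C)(C)O[C@@H]3C=C[C@]2(C)[C@@H](O[Si](C)(C)C(C)(C)C)[C@H](O[Si](C)(C)C(C)(C)C)CC(C)=C
F8 | step 27 | macrocyclic aldol adduct | CC(C)(C)[Si](C)(C)O[C@@H]1[C@H]2[C@]3(C)OC(C)(C)O[C@@H]3C=C[C@]2(C)[C@@H](O[Si](C)(C)C(C)(C)C)[C@H](O[Si](C)(C)C(C)(C)C)C/C(C)=C\[C@H](OCOC)[C@@]1(O)C(OCOC)C(=O)OC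
F9 | step 27 | macrocyclic α-hydroxy lactone | CC(C)(C)[Si](C)(C)O[C@@H]1[C@H]2[C@]3(C)OC(C)(C)O[C@@H]3C=C[C@]2(C)[C@@H](O[Si](C)(C)C(C)(C)C)[C@H](O[Si](C)(C)C(C)(C)C)C/C(C)=C\[C@@H]2OC(=O)C(O)[C@]21O
F10 | step 27 | macrocyclic α-keto lactone | CC(C)(C)[Si](C)(C)O[C@@H]1[C@H]2[C@]3(C)OC(C)(C)O[C@@H]3C=C[C@]2(C)[C@@H](O[Si](C)(C)C(C)(C)C)[C@H](O[Si](C)(C)C(C)(C)C)C/C(C)=C\[C@@H]2OC(=O)C(=O)[C@]21O
A1 | alternative 1 | β-hydroxy-γ-lactone with the C8 carbinol (9-O-TBS, 2,3- and 11,12-acetonides) | CC(C)(C)[Si](C)(C)O[C@@H]1[C@H]2[C@]3(C)OC(C)(C)O[C@@H]3C=C[C@]2(C)[C@H]4OC(C)(C)O[C@@H]4C/C(C)=C\[C@@H]2OC(=O)[C@H](C)[C@]21O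
A2 | alternative 2 | ten-membered C8 ketone with C1 and C10 set (7-O-MOM, 11,12-acetonide) | C1[C@@H]([C@]3(C)OC(C)(C)O[C@@H]3C=C)[C@](C)(C=C)/C=C/C/C(C)=C\[C@H](OCOC)C1=O
A3 | alternative 3 | ring A-fused cyclodeca-2,5-dienone (C7 ketone, 9-O-TBS, 11,12-acetonide) | CC(C)(C)[Si](C)(C)O[C@@H]1[C@H]2[C@]3(C)OC(C)(C)O[C@@H]3C=C[C@]2(C)/C=C\C/C(C)=C\C(=O)C1
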